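**Retrosynthetic overview**
1. Target ⇒ cut the C16–O acyl bond: alkoxide of the saponified butenolide ent-labda-8(17),13-dien-15,16-olide plus (R)-2-methylbutanoyl imidazolide; the lactone ring is what fixes the acid cis to CH2O (13Z).
2. Butenolide ⇒ photochemical E/Z isomerisation–lactonisation of methyl 16-hydroxy-ent-labda-8(17),13-dien-15-oate.
3. Key step: the C16–O bond of that hydroxy ester ⇒ [2,3]-sigmatropic selenoxide-to-selenenate rearrangement of the 14-phenylselanyl 13(16)-ene ester.
4. Allyl selenide ⇒ deconjugative α-selenenylation of methyl copalate ⇐ (−)-copalic acid.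
5. Ring order: rings A and B (C5, C9, C10) are bought intact in copalic acid and never opened; the only ring made is the temporary butenolide (step 4), reopened in step 5; the side-chain stereocentre is bought in (R)-2-methylbutanoic acid.

Assumption: (−)-copalic acid (bulk diterpene acid of inexpensive commercial copaiba oleoresin, also a catalogue compound) and (R)-(−)-2-methylbutanoic acid count as purchasable chiral-pool materials; labdane numbering (C1–C20) is used for locants.

**Route**

Step 1
Reactants: 1 (−)-copalic acid [ent-labda-8(17),13E-dien-15-oic acid; decalin (5R,9R,10R)]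
Product: 3 methyl copalate [methyl ent-labda-8(17),13E-dien-15-oate], via potassium copalate 2 (not isolated)
Conditions: K2CO3 (1.5 equiv), MeI (1.5 equiv), DMF, rt
Reagents that add atoms: iodomethane, CI
Why: Carboxylate O-alkylation (SN2 on MeI) masks the acid so that one equivalent of amide base gives the ester dienolate and the later lactonisation has a leaving group; no stereocentre or alkene is touched.

Step 2
Reactants: 3 methyl copalate
Product: 5 methyl (14RS)-14-(phenylselanyl)-ent-labda-8(17),13(16)-dien-15-oate, via lithium dienolate 4 (not isolated)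
Conditions: LiN(iPr)2 (1.1 equiv, commercial solution), THF, −78 °C; then PhSeBr (1.0 equiv), −78 °C
Reagents that add atoms: benzeneselenenyl bromide, Br[Se]c1ccccc1
Why: Lithium-directed kinetic deprotonation removes a proton from the γ-methyl (C16) that lies cis to the ester, and the resulting dienolate is selenenylated at Cα (deconjugative α-selenenylation), which at −78 °C outruns addition of PhSeBr to the 8(17)-alkene; the new C14 centre forms as a mixture and is erased in step 3.

Step 3
Reactants: 5 methyl (14RS)-14-(phenylselanyl)-ent-labda-8(17),13(16)-dien-15-oate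
Product: 8 methyl (13E)-16-hydroxy-ent-labda-8(17),13-dien-15-oate, via allyl selenoxide 6 (not isolated), via allyl selenenate 7 (not isolated)
Conditions: 30% aq. H2O2 (2.2 equiv), pyridine (2.5 equiv), CH2Cl2, 0 °C
Reagents that add atoms: hydrogen peroxide, OO
Why: The allylic selenoxide has no syn β-hydrogen to eliminate, so it undergoes the [2,3]-sigmatropic selenoxide–selenenate rearrangement that forms the C16–O bond and moves the alkene to C13=C14, after which the selenenate is hydrolysed in situ; the ester is expected to sit pseudo-equatorial in the envelope transition state (as the α-substituent does in SeO2 oxidations) and end trans to CH2O (13E), and any 13Z isomer simply lactonises to 10 and converges in step 4.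

Step 4
Reactants: 8 methyl (13E)-16-hydroxy-ent-labda-8(17),13-dien-15-oate
Product: 10 ent-labda-8(17),13-dien-15,16-olide, via 13Z hydroxy ester 9 (not isolated)
Conditions: hν (254 nm, quartz), degassed MeCN, PPTS (5 mol %), rt
Reagents that add atoms: none
Why: Direct excitation of the enoate equilibrates the 13E and 13Z isomers (photochemical E/Z isomerisation) and only the 13Z isomer can lactonise (acid-catalysed 5-exo-trig transesterification), which drains the mixture into the butenolide and locks C15 and C16 cis.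

Step 5
Reactants: 10 ent-labda-8(17),13-dien-15,16-olide; 11 (R)-(−)-2-methylbutanoic acid
Product: 16 (13Z)-16-[(2R)-2-methylbutanoyloxy]-ent-labda-8(17),13-dien-15-oic acid (CNP0176758.1), via lithium hydroxy carboxylate 12 (not isolated), via dilithium alkoxide carboxylate 13 (not isolated), via acyl imidazolide 14 (not isolated), via lithium carboxylate 15 (not isolated)
Conditions: a) LiOH·H2O (1.05 equiv), THF–H2O, 0 °C to rt, then evaporate and dry by toluene azeotrope; b) LiN(SiMe3)2 (1.0 equiv), THF–DMPU, −78 °C; c) add 14 [made from 11 and 1,1'-carbonyldiimidazole (1.05 equiv), THF, rt], −78 to 0 °C; d) cold 0.5 M aq. HCl to pH 3, EtOAc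
Reagents that add atoms: lithium hydroxide, [Li+].[OH-]
Why: Saponification opens the lactone without touching the fixed Z alkene, and the alkoxide, far more nucleophilic than the neighbouring carboxylate, is acylated chemoselectively by the acyl imidazolide (Staab esterification) under conditions that leave the purchased (R) α-stereocentre intact; cold acidification then frees the acid, which cannot relactonise because O16 is acylated.

**Compound list**
1 | (−)-copalic acid, ent-labda-8(17),13E-dien-15-oic acid [(2E)-3-methyl-5-[(1R,4aR,8aR)-5,5,8a-trimethyl-2-methylidenedecahydronaphthalen-1-yl]pent-2-enoic acid] | C=C1CC[C@@H]2C(C)(C)CCC[C@@]2(C)[C@@H]1CC/C(C)=C/C(=O)O | starting material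
2 | potassium ent-labda-8(17),13E-dien-15-oate | C=C1CC[C@@H]2C(C)(C)CCC[C@@]2(C)[C@@H]1CC/C(C)=C/C(=O)[O-].[K+] | intermediate
3 | methyl ent-labda-8(17),13E-dien-15-oate (methyl copalate) | C=C1CC[C@@H]2C(C)(C)CCC[C@@]2(C)[C@@H]1CC/C(C)=C/C(=O)OC | intermediate
4 | lithium dienolate of 3 (C13=C16 exocyclic, C14=C15 enolate; enolate geometry not defined) | C=C1CC[C@@H]2C(C)(C)CCC[C@@]2(C)[C@@H]1CCC(=C)C=C(OC)[O-].[Li+] | intermediate
5 | methyl (14RS)-14-(phenylselanyl)-ent-labda-8(17),13(16)-dien-15-oate (C14 epimer mixture) | C=C1CC[C@@H]2C(C)(C)CCC[C@@]2(C)[C@@H]1CCC(=C)C([Se]c3ccccc3)C(=O)OC | intermediate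
6 | methyl (14RS)-14-(phenylseleninyl)-ent-labda-8(17),13(16)-dien-15-oate | C=C1CC[C@@H]2C(C)(C)CCC[C@@]2(C)[C@@H]1CCC(=C)C([Se](=O)c3ccccc3)C(=O)OC | intermediate
7 | methyl (13E)-16-(phenylselanyloxy)-ent-labda-8(17),13-dien-15-oate | C=C1CC[C@@H]2C(C)(C)CCC[C@@]2(C)[C@@H]1CC/C(CO[Se]c3ccccc3)=C\C(=O)OC | intermediate
8 | methyl (13E)-16-hydroxy-ent-labda-8(17),13-dien-15-oate (CH2OH trans to CO2Me) | C=C1CC[C@@H]2C(C)(C)CCC[C@@]2(C)[C@@H]1CC/C(CO)=C\C(=O)OC | intermediate
9 | methyl (13Z)-16-hydroxy-ent-labda-8(17),13-dien-15-oate (CH2OH cis to CO2Me) | C=C1CC[C@@H]2C(C)(C)CCC[C@@]2(C)[C@@H]1CC/C(CO)=C/C(=O)OC | intermediate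
10 | ent-labda-8(17),13-dien-15,16-olide [4-{2-[(1R,4aR,8aR)-5,5,8a-trimethyl-2-methylidenedecahydronaphthalen-1-yl]ethyl}furan-2(5H)-one] | C=C1CC[C@@H]2C(C)(C)CCC[C@@]2(C)[C@@H]1CCC3=CC(=O)OC3 | intermediate
11 | (R)-(−)-2-methylbutanoic acid | CC[C@@H](C)C(=O)O | starting material
12 | lithium (13Z)-16-hydroxy-ent-labda-8(17),13-dien-15-oate | C=C1CC[C@@H]2C(C)(C)CCC[C@@]2(C)[C@@H]1CC/C(CO)=C/C(=O)[O-].[Li+] | intermediate
13 | dilithium (13Z)-16-oxido-ent-labda-8(17),13-dien-15-oate | C=C1CC[C@@H]2C(C)(C)CCC[C@@]2(C)[C@@H]1CC/C(C[O-])=C/C(=O)[O-].[Li+].[Li+] | intermediate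
14 | 1-[(2R)-2-methylbutanoyl]-1H-imidazole | CC[C@@H](C)C(=O)n1ccnc1 | intermediate
15 | lithium (13Z)-16-[(2R)-2-methylbutanoyloxy]-ent-labda-8(17),13-dien-15-oate | C=C1CC[C@@H]2C(C)(C)CCC[C@@]2(C)[C@@H]1CC/C(=C/C(=O)[O-])COC(=O)[C@H](C)CC.[Li+] | intermediate
16 | (13Z)-16-[(2R)-2-methylbutanoyloxy]-ent-labda-8(17),13-dien-15-oic acid [(2Z)-3-({[(2R)-2-methylbutanoyl]oxy}methyl)-5-[(1R,4aR,8aR)-5,5,8a-trimethyl-2-methylidenedecahydronaphthalen-1-yl]pent-2-enoic acid] | C=C1CC[C@@H]2C(C)(C)CCC[C@@]2(C)[C@@H]1CC/C(=C/C(=O)O)COC(=O)[C@H](C)CC | target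

**Step count**
Total steps: 5. Longest linear sequence: 5 steps (1 → 3 → 5 → 8 → 10 → 16); 11 enters in step 5.

**Steps most likely to fail**

Step 5 (acylation of O16 beside a free carboxylate). The carboxylate may be activated instead and relactonise to 10, or the cis acyloxy acid may lose its ester on slow work-up. Fallback, setting out from 10 through its saponification salt 12 and returning at 16: silylate only the carboxylate of 12 with iPr3SiCl in DMF without amine base, giving tri(propan-2-yl)silyl (13Z)-16-hydroxy-ent-labda-8(17),13-dien-15-oate F5, whose hindered silyl ester does not lactonise readily. Acylate the free hydroxyl with imidazolide 14 and catalytic DBU to tri(propan-2-yl)silyl (13Z)-16-[(2R)-2-methylbutanoyloxy]-ent-labda-8(17),13-dien-15-oate F6. Cleave the silyl ester with HF·pyridine in THF at 0 °C to give 16.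

Step 4 (photo-lactonisation). The excited enoate may photodeconjugate through γ-hydrogen transfer instead of cleanly isomerising. Fallback, setting out from 8 and returning at 10, with thermal equilibration at the aldehyde level:
- MnO2 in CH2Cl2 oxidises the allylic alcohol to methyl (13E)-16-oxo-ent-labda-8(17),13-dien-15-oate F2.
- LiOH in THF–H2O hydrolyses the ester to lithium 16-oxo-ent-labda-8(17),13-dien-15-oate F3, whose doubly activated C13=C14 bond equilibrates between 13E and 13Z by reversible conjugate addition of hydroxide.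
- Cold aq. HCl (pH 3) lets the 13Z aldehyde acid close irreversibly to the pseudo-acid (16RS)-16-hydroxy-ent-labda-8(17),13-dien-15,16-olide F4, which pulls the remaining 13E acid through.
- LiBH4 in THF at 0 °C reduces the ring-opened aldehyde of F4 to the hydroxy carboxylate 12, and acidification closes it to 10.

Step 3 (selenoxide rearrangement). PhSeOH or perseleninic acid formed from the selenium by-products can attack the 8(17)-methylene. Fallback, setting out from 3 and returning at 10, with no selenium: hydroxylate dienolate 4 at C14 with MoO(O2)2·C5H5N·OP(NMe2)3 in THF at −78 °C to methyl (14RS)-14-hydroxy-ent-labda-8(17),13(16)-dien-15-oate F1. Treat F1 with Ph3SiOReO3 (2 mol %, Et2O, 0 °C): the allyl perrhenate shuttles oxygen between C14 and C16 by reversible [3,3]-sigmatropic shifts, and because only the 13Z hydroxy ester 9 can lactonise (8 re-enters the equilibrium), the mixture drains into 10.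

**Further compounds**
F1 | step 3 | methyl (14RS)-14-hydroxy-ent-labda-8(17),13(16)-dien-15-oate | C=C1CC[C@@H]2C(C)(C)CCC[C@@]2(C)[C@@H]1CCC(=C)C(O)C(=O)OC
F2 | step 4 | methyl (13E)-16-oxo-ent-labda-8(17),13-dien-15-oate | C=C1CC[C@@H]2C(C)(C)CCC[C@@]2(C)[C@@H]1CC/C(C=O)=C\C(=O)OC
F3 | step 4 | lithium 16-oxo-ent-labda-8(17),13-dien-15-oate (equilibrating 13E/13Z mixture) | C=C1CC[C@@H]2C(C)(C)CCC[C@@]2(C)[C@@H]1CCC(C=O)=CC(=O)[O-].[Li+]
F4 | step 4 | (16RS)-16-hydroxy-ent-labda-8(17),13-dien-15,16-olide | C=C1CC[C@@H]2C(C)(C)CCC[C@@]2(C)[C@@H]1CCC3=CC(=O)OC3O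
F5 | step 5 | tri(propan-2-yl)silyl (13Z)-16-hydroxy-ent-labda-8(17),13-dien-15-oate | C=C1CC[C@@H]2C(C)(C)CCC[C@@]2(C)[C@@H]1CC/C(CO)=C/C(=O)O[Si](C(C)C)(C(C)C)C(C)C
F6 | step 5 | tri(propan-2-yl)silyl (13Z)-16-[(2R)-2-methylbutanoyloxy]-ent-labda-8(17),13-dien-15-oate | C=C1CC[C@@H]2C(C)(C)CCC[C@@]2(C)[C@@H]1CC/C(=C/C(=O)O[Si](C(C)C)(C(C)C)C(C)C)COC(=O)[C@H](C)CC
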